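The ten-membered carbocycle is closed last, across C7–C8 (germacrane numbering), the bond that links the α-methylene-γ-butyrolactone to the carbinol bearing the methacrylate. The precursor is an open (Z,Z)-dienyl chain that ends in a β,γ-unsaturated C8 aldehyde and in a preformed (6R)-3-(bromomethyl)butenolide. Chromium(II) turns the allylic bromide into an allylchromium that attacks the aldehyde through C7 (SE2′): one operation closes the ring, forms C7–C8, sets C7 and C8 and unveils the exocyclic C11=C13 methylene. The feature exploited is the 1,2-relation between the C8 oxygen and the β-carbon C7 of the α-methylene lactone. Both trisubstituted olefins come from hydroxyl-directed trans-hydroalumination/iodination; C8 is inverted during esterification.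

Key step: step 14

Remark on numbering: atoms are named by germacrane numbering of the target (ring C1–C10, lactone O on C6, C11–C13 methylene lactone, C14 hydroxymethyl on C10, C15 methyl on C4). TBS = tert-butyldimethylsilyl, PMB = 4-methoxybenzyl.
Assumption: (R,R)-ProPhenol stands for the ligand antipode that gives the S carbinols drawn in steps 1 and 6; if the sense of induction is the opposite, the (S,S) ligand is used.
Assumption: compounds 12, 17 and 21 are bought.

Step 1
Reactants: 1 (E)-but-2-enal; 2 propyne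
Product: 4 (4S,5E)-hept-5-en-2-yn-4-ol, via methyl(prop-1-yn-1-yl)zinc 3 (not isolated)
Conditions: (R,R)-ProPhenol (10 mol %), Me2Zn, toluene, 0 °C to rt
Reagents that add atoms: none
Why: Zn–ProPhenol-catalysed enantioselective alkynylation of an enal, in which the alkynylzinc adds 1,2 to the aldehyde inside the chiral dinuclear zinc pocket and sets the future C6 carbinol as S.

Step 2
Reactants: 4 (4S,5E)-hept-5-en-2-yn-4-ol
Product: 6 (2Z,4S,5E)-2-iodohepta-2,5-dien-4-ol, via sodium vinylalanate 5 (not isolated)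
Conditions: Red-Al, THF, 0 °C to rt; EtOAc; then I2, −78 to 0 °C
Reagents that add atoms: iodine, II
Why: Hydroxyl-directed trans-hydroalumination of the propargylic alcohol puts Al on the distal alkyne carbon, and iodinolysis with retention gives the (Z)-vinyl iodide that fixes the C4=C5 geometry (C3 will end cis to C6).

Step 3
Reactants: 6 (2Z,4S,5E)-2-iodohepta-2,5-dien-4-ol
Product: 7 (2Z,4S,5E)-2-iodo-4-[(4-methoxybenzyl)oxy]hepta-2,5-diene
Conditions: NaH, PMBCl, n-Bu4NI (cat.), THF/DMF, 0 °C to rt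
Reagents that add atoms: 4-methoxybenzyl chloride, COc1ccc(CCl)cc1
Why: Williamson etherification gives a PMB ether that should survive the organolithium, hydride and palladium steps and is removed oxidatively later.

Step 4
Reactants: 7 PMB-protected vinyl iodide; 8 ethylene oxide
Product: 10 (3Z,5S,6E)-5-[(4-methoxybenzyl)oxy]-3-methylocta-3,6-dien-1-ol, via vinyllithium 9 (not isolated)
Conditions: t-BuLi (2.1 equiv), Et2O, −78 °C; then ethylene oxide, BF3·OEt2, −78 °C
Reagents that add atoms: none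
Why: Lithium–iodine exchange with retention of the Z geometry, followed by BF3-promoted SN2 opening of the epoxide by the vinyllithium, adds C3–C2 as a primary alcohol.

Step 5
Reactants: 10 homoallylic alcohol
Product: 11 (3Z,5S,6E)-5-[(4-methoxybenzyl)oxy]-3-methylocta-3,6-dienal
Conditions: Dess–Martin periodinane, NaHCO3, CH2Cl2, 0 °C; used crude
Reagents that add atoms: none
Why: Dess–Martin oxidation under buffered, non-basic conditions should give the β,γ-unsaturated aldehyde without migration of the Z-trisubstituted olefin.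

Step 6
Reactants: 11 β,γ-unsaturated aldehyde; 12 tert-butyldimethyl(prop-2-yn-1-yloxy)silane
Product: 14 (4S,6Z,8S,9E)-1-[(tert-butyldimethylsilyl)oxy]-8-[(4-methoxybenzyl)oxy]-6-methylundeca-6,9-dien-2-yn-4-ol, via alkynyl(methyl)zinc 13 (not isolated)
Conditions: (R,R)-ProPhenol (20 mol %), Me2Zn, Ph3P=O (40 mol %), toluene, 0 °C; slow addition of 11
Reagents that add atoms: none
Why: A second Zn–ProPhenol alkynylation sets the C2 carbinol as S under catalyst control (the remote C6 centre should exert no bias), and slow addition keeps enolisation of the aldehyde down.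

Step 7
Reactants: 14 propargylic alcohol
Product: 16 (2Z,4S,6Z,8S,9E)-1-[(tert-butyldimethylsilyl)oxy]-2-iodo-8-[(4-methoxybenzyl)oxy]-6-methylundeca-2,6,9-trien-4-ol, via sodium vinylalanate 15 (not isolated)
Conditions: Red-Al, THF, −20 to 0 °C; EtOAc; then I2, −78 °C
Reagents that add atoms: iodine, II
Why: The same hydroxyl-directed trans-hydroalumination/iodination delivers H to C1 and I to C10, so that iodine stands cis to C2.

Step 8
Reactants: 16 vinyl iodide; 17 (1,3-dioxolan-2-ylmethyl)zinc bromide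
Product: 18 (2E,4S,6Z,8S,9E)-2-{[(tert-butyldimethylsilyl)oxy]methyl}-1-(1,3-dioxolan-2-yl)-8-[(4-methoxybenzyl)oxy]-6-methylundeca-2,6,9-trien-4-ol
Conditions: Pd(PPh3)4 (5 mol %), 17 (3 equiv), THF, 50 °C
Reagents that add atoms: none
Why: Negishi sp2–sp3 coupling with retention at the vinyl iodide puts C9 cis to C2 (the C1=C10 geometry of the target) and brings C8 as a dioxolane-masked aldehyde, the free alcohol being tolerated as its zinc alkoxide.

Step 9
Reactants: 18 dioxolane alcohol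
Product: 19 (2E,4S,6Z,8S,9E)-2-{[(tert-butyldimethylsilyl)oxy]methyl}-1-(1,3-dioxolan-2-yl)-8-[(4-methoxybenzyl)oxy]-6-methylundeca-2,6,9-trien-4-yl acetate
Conditions: Ac2O, pyridine, DMAP (cat.), CH2Cl2, 0 °C to rt
Reagents that add atoms: acetic anhydride, CC(=O)OC(C)=O
Why: DMAP-catalysed acetylation installs the C2 acetate of the target after the last hydride and organometallic steps.

Step 10
Reactants: 19 PMB ether acetate
Product: 20 (2E,4S,6Z,8S,9E)-2-{[(tert-butyldimethylsilyl)oxy]methyl}-1-(1,3-dioxolan-2-yl)-8-hydroxy-6-methylundeca-2,6,9-trien-4-yl acetate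
Conditions: DDQ, CH2Cl2/pH 7 buffer, 0 °C
Reagents that add atoms: none
Why: Oxidative PMB cleavage through the benzylic oxocarbenium ion should free the C6 alcohol and leave silyl ether, acetate, acetal and olefins untouched.

Step 11
Reactants: 20 C6 alcohol; 21 2-(bromomethyl)prop-2-enoic acid
Product: 23 (2E,4S,6Z,8S,9E)-4-(acetyloxy)-2-{[(tert-butyldimethylsilyl)oxy]methyl}-1-(1,3-dioxolan-2-yl)-6-methylundeca-2,6,9-trien-8-yl 2-(bromomethyl)prop-2-enoate, via 2-(bromomethyl)prop-2-enoyl chloride 22 (not isolated)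
Conditions: 21, (COCl)2, DMF (cat.), CH2Cl2, 0 °C; then 20, 2,6-lutidine, CH2Cl2, −30 to 0 °C
Reagents that add atoms: none
Why: Acylation of the secondary alcohol by the acid chloride under a hindered base should give the ester without SN2′ attack of the base on the allylic bromide.

Step 12
Reactants: 23 2-(bromomethyl)acrylate
Product: 24 (1Z,4S,5E)-1-[(2R)-4-(bromomethyl)-5-oxo-2,5-dihydrofuran-2-yl]-6-{[(tert-butyldimethylsilyl)oxy]methyl}-7-(1,3-dioxolan-2-yl)-2-methylhepta-1,5-dien-4-yl acetate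
Conditions: Hoveyda–Grubbs II (10 mol %), toluene (5 mM), 70 °C
Reagents that add atoms: none
Why: Ring-closing metathesis, in which the phosphine-free ruthenium carbene loads at the propenyl group and closes the five-membered ring onto the 1,1-disubstituted acrylate with loss of propene, while the trisubstituted olefins are too hindered to react and C6 is not touched.

Step 13
Reactants: 24 butenolide acetal
Product: 26 (1Z,4S,5E)-1-[(2R)-4-(bromomethyl)-5-oxo-2,5-dihydrofuran-2-yl]-6-{[(tert-butyldimethylsilyl)oxy]methyl}-2-methyl-8-oxoocta-1,5-dien-4-yl acetate, via collidinium acetal triflate 25 (not isolated)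
Conditions: TESOTf, 2,4,6-collidine, CH2Cl2, 0 °C; then H2O; used crude
Reagents that add atoms: water, O
Why: Silyl triflate/collidine acetal cleavage turns the dioxolane into a pyridinium N,O-acetal that water hydrolyses near neutral pH, which should spare the TBS ether, allylic acetate and allylic bromide and avoid conjugation of the β,γ-unsaturated aldehyde.

Step 14
Reactants: 26 bromomethylbutenolide aldehyde
Product: 28 (3aR,4S,6E,8S,10Z,11aR)-6-{[(tert-butyldimethylsilyl)oxy]methyl}-4-hydroxy-10-methyl-3-methylidene-2-oxo-2,3,3a,4,5,8,9,11a-octahydrocyclodeca[b]furan-8-yl acetate (the 8α-alcohol), via allylchromium(III) dichloride 27 (not isolated)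
Conditions: CrCl2 (8 equiv), THF/DMF (10:1), rt, slow addition of 26 (final 2 mM)
Reagents that add atoms: none
Why: CrCl2 reduces the allylic C13–Br bond by two one-electron transfers to the σ-allylchromium(III) species 27, which adds through its γ-carbon C7 to the tethered C8 aldehyde in a six-membered chair transition state (SE2′) and moves the double bond to the exocyclic C11=C13 position. The closest known reactions are the Cr- or Zn-mediated Barbier allylation of aldehydes with 3-(bromomethyl)furan-2(5H)-ones and the Nozaki–Hiyama–Kishi macrocyclisation of 2-(bromomethyl)acrylates onto aldehydes. The ten-membered ring closes in a 10-exo-trig mode and the existing butenolide ends trans-fused. C7 is controlled by C6, the aldehyde being delivered to the butenolide face opposite the C5 alkenyl substituent (6,7-trans, 7R); C8 is controlled by the Zimmerman–Traxler chair, in which the ring-locked allyl unit (C6 trans to CH2Cr) and a pseudo-equatorial C9 lead to the 8S (8α) alcohol, the centre that step 15 inverts. The step needs γ- over α-attack (10- versus 12-membered ring) and cyclisation over oligomerisation; the first is secured by the cyclic SE2′ transition state of allylchromium reagents, the second by slow addition at high dilution and by the two Z-olefins, which fold the chain and bring C8 within reach of C7. Acetate, silyl ether and lactone are inert to Cr(II).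

Step 15
Reactants: 28 8α-alcohol; 29 methacrylic acid
Product: 30 (3aR,4R,6E,8S,10Z,11aR)-8-(acetyloxy)-6-{[(tert-butyldimethylsilyl)oxy]methyl}-10-methyl-3-methylidene-2-oxo-2,3,3a,4,5,8,9,11a-octahydrocyclodeca[b]furan-4-yl 2-methylprop-2-enoate
Conditions: PPh3, DIAD, toluene, 0 °C to rt
Reagents that add atoms: none
Why: Mitsunobu esterification, in which methacrylate displaces the alkoxyphosphonium ion of the 8α-alcohol by SN2 with inversion and so gives the 8β (8R) ester.

Step 16
Reactants: 30 silyl-protected methacrylate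
Product: 31 (3aR,4R,6E,8S,10Z,11aR)-8-(acetyloxy)-6-(hydroxymethyl)-10-methyl-3-methylidene-2-oxo-2,3,3a,4,5,8,9,11a-octahydrocyclodeca[b]furan-4-yl 2-methylprop-2-enoate (CNP0138477.1)
Conditions: HF·pyridine, pyridine, THF, 0 °C to rt
Reagents that add atoms: none
Why: Fluoride cleavage of the primary allylic TBS ether under buffered conditions should leave both esters and the α-methylene lactone intact.

Compound list
1 | (E)-but-2-enal | C/C=C/C=O | starting material
2 | propyne | CC#C | starting material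
3 | methyl(prop-1-yn-1-yl)zinc | C[Zn]C#CC | intermediate
4 | (4S,5E)-hept-5-en-2-yn-4-ol | CC#C[C@@H](O)/C=C/C | intermediate
5 | sodium vinylalanate of 4 (five-membered O–Al–C=C–C ring, two 2-methoxyethoxy groups on Al) | [Na+].C/C=C/[C@@H]1O[Al-](OCCOC)(OCCOC)C(C)=C1 | intermediate
6 | (2Z,4S,5E)-2-iodohepta-2,5-dien-4-ol | I/C(C)=C\[C@@H](O)/C=C/C | intermediate
7 | (2Z,4S,5E)-2-iodo-4-[(4-methoxybenzyl)oxy]hepta-2,5-diene | I/C(C)=C\[C@@H](OCc1ccc(OC)cc1)/C=C/C | intermediate
8 | ethylene oxide | C1CO1 | starting material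
9 | (2E,4S,5E)-4-[(4-methoxybenzyl)oxy]hepta-2,5-dien-2-yllithium | [Li]/C(C)=C\[C@@H](OCc1ccc(OC)cc1)/C=C/C | intermediate
10 | (3Z,5S,6E)-5-[(4-methoxybenzyl)oxy]-3-methylocta-3,6-dien-1-ol | OCC/C(C)=C\[C@@H](OCc1ccc(OC)cc1)/C=C/C | intermediate
11 | (3Z,5S,6E)-5-[(4-methoxybenzyl)oxy]-3-methylocta-3,6-dienal | O=CC/C(C)=C\[C@@H](OCc1ccc(OC)cc1)/C=C/C | intermediate
12 | tert-butyldimethyl(prop-2-yn-1-yloxy)silane | C#CCO[Si](C)(C)C(C)(C)C | starting material
13 | {3-[(tert-butyldimethylsilyl)oxy]prop-1-yn-1-yl}(methyl)zinc | C[Zn]C#CCO[Si](C)(C)C(C)(C)C | intermediate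
14 | (4S,6Z,8S,9E)-1-[(tert-butyldimethylsilyl)oxy]-8-[(4-methoxybenzyl)oxy]-6-methylundeca-6,9-dien-2-yn-4-ol | CC(C)(C)[Si](C)(C)OCC#C[C@@H](O)C/C(C)=C\[C@@H](OCc1ccc(OC)cc1)/C=C/C | intermediate
15 | sodium vinylalanate of 14 (five-membered O–Al–C=C–C ring, Al on C10) | [Na+].COCCO[Al-]1(OCCOC)O[C@@H](C/C(C)=C\[C@@H](OCc2ccc(OC)cc2)/C=C/C)C=C1CO[Si](C)(C)C(C)(C)C | intermediate
16 | (2Z,4S,6Z,8S,9E)-1-[(tert-butyldimethylsilyl)oxy]-2-iodo-8-[(4-methoxybenzyl)oxy]-6-methylundeca-2,6,9-trien-4-ol | CC(C)(C)[Si](C)(C)OC/C(I)=C/[C@@H](O)C/C(C)=C\[C@@H](OCc1ccc(OC)cc1)/C=C/C | intermediate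
17 | (1,3-dioxolan-2-ylmethyl)zinc bromide | Br[Zn]CC1OCCO1 | starting material
18 | (2E,4S,6Z,8S,9E)-2-{[(tert-butyldimethylsilyl)oxy]methyl}-1-(1,3-dioxolan-2-yl)-8-[(4-methoxybenzyl)oxy]-6-methylundeca-2,6,9-trien-4-ol | CC(C)(C)[Si](C)(C)OC/C(CC1OCCO1)=C/[C@@H](O)C/C(C)=C\[C@@H](OCc2ccc(OC)cc2)/C=C/C | intermediate
19 | (2E,4S,6Z,8S,9E)-2-{[(tert-butyldimethylsilyl)oxy]methyl}-1-(1,3-dioxolan-2-yl)-8-[(4-methoxybenzyl)oxy]-6-methylundeca-2,6,9-trien-4-yl acetate | CC(C)(C)[Si](C)(C)OC/C(CC1OCCO1)=C/[C@@H](OC(C)=O)C/C(C)=C\[C@@H](OCc2ccc(OC)cc2)/C=C/C | intermediate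
20 | (2E,4S,6Z,8S,9E)-2-{[(tert-butyldimethylsilyl)oxy]methyl}-1-(1,3-dioxolan-2-yl)-8-hydroxy-6-methylundeca-2,6,9-trien-4-yl acetate | CC(C)(C)[Si](C)(C)OC/C(CC1OCCO1)=C/[C@@H](OC(C)=O)C/C(C)=C\[C@@H](O)/C=C/C | intermediate
21 | 2-(bromomethyl)prop-2-enoic acid | C=C(CBr)C(=O)O | starting material
22 | 2-(bromomethyl)prop-2-enoyl chloride | C=C(CBr)C(=O)Cl | intermediate
23 | (2E,4S,6Z,8S,9E)-4-(acetyloxy)-2-{[(tert-butyldimethylsilyl)oxy]methyl}-1-(1,3-dioxolan-2-yl)-6-methylundeca-2,6,9-trien-8-yl 2-(bromomethyl)prop-2-enoate | CC(C)(C)[Si](C)(C)OC/C(CC1OCCO1)=C/[C@@H](OC(C)=O)C/C(C)=C\[C@@H](OC(=O)C(=C)CBr)/C=C/C | intermediate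
24 | (1Z,4S,5E)-1-[(2R)-4-(bromomethyl)-5-oxo-2,5-dihydrofuran-2-yl]-6-{[(tert-butyldimethylsilyl)oxy]methyl}-7-(1,3-dioxolan-2-yl)-2-methylhepta-1,5-dien-4-yl acetate | CC(C)(C)[Si](C)(C)OC/C(CC1OCCO1)=C/[C@@H](OC(C)=O)C/C(C)=C\[C@H]1OC(=O)C(CBr)=C1 | intermediate
25 | 2,4,6-trimethylpyridinium N,O-acetal triflate of 24 (C8 bearing the pyridinium and an OCH2CH2OSiEt3 group) | CC(C)(C)[Si](C)(C)OC/C(CC(OCCO[Si](CC)(CC)CC)[n+]2c(C)cc(C)cc2C)=C/[C@@H](OC(C)=O)C/C(C)=C\[C@H]1OC(=O)C(CBr)=C1.[O-]S(=O)(=O)C(F)(F)F | intermediate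
26 | (1Z,4S,5E)-1-[(2R)-4-(bromomethyl)-5-oxo-2,5-dihydrofuran-2-yl]-6-{[(tert-butyldimethylsilyl)oxy]methyl}-2-methyl-8-oxoocta-1,5-dien-4-yl acetate | CC(C)(C)[Si](C)(C)OC/C(CC=O)=C/[C@@H](OC(C)=O)C/C(C)=C\[C@H]1OC(=O)C(CBr)=C1 | intermediate
27 | allylchromium(III) dichloride from 26 (CrCl2 on C13 in place of Br) | CC(C)(C)[Si](C)(C)OC/C(CC=O)=C/[C@@H](OC(C)=O)C/C(C)=C\[C@H]1OC(=O)C(C[Cr](Cl)Cl)=C1 | intermediate
28 | (3aR,4S,6E,8S,10Z,11aR)-6-{[(tert-butyldimethylsilyl)oxy]methyl}-4-hydroxy-10-methyl-3-methylidene-2-oxo-2,3,3a,4,5,8,9,11a-octahydrocyclodeca[b]furan-8-yl acetate | O[C@H]1C/C(CO[Si](C)(C)C(C)(C)C)=C\[C@@H](OC(C)=O)C/C(C)=C\[C@H]2OC(=O)C(=C)[C@@H]21 | intermediate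
29 | methacrylic acid | C=C(C)C(=O)O | starting material
30 | (3aR,4R,6E,8S,10Z,11aR)-8-(acetyloxy)-6-{[(tert-butyldimethylsilyl)oxy]methyl}-10-methyl-3-methylidene-2-oxo-2,3,3a,4,5,8,9,11a-octahydrocyclodeca[b]furan-4-yl 2-methylprop-2-enoate | C=C(C)C(=O)O[C@@H]1C/C(CO[Si](C)(C)C(C)(C)C)=C\[C@@H](OC(C)=O)C/C(C)=C\[C@H]2OC(=O)C(=C)[C@@H]21 | intermediate
31 | (3aR,4R,6E,8S,10Z,11aR)-8-(acetyloxy)-6-(hydroxymethyl)-10-methyl-3-methylidene-2-oxo-2,3,3a,4,5,8,9,11a-octahydrocyclodeca[b]furan-4-yl 2-methylprop-2-enoate | C=C(C)C(=O)O[C@@H]1C/C(CO)=C\[C@@H](OC(C)=O)C/C(C)=C\[C@H]2OC(=O)C(=C)[C@@H]21 | target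

Total step count: 16. Longest linear sequence: 16 steps (1 to 31).

Steps most likely to fail

Step 14 (ring closure). The tethered allylchromium may couple between molecules or be protonated before it reaches the aldehyde, and the ring constraint may override the chair and erode the facial selectivity at C8. The fallback sets out from 20 and comes back at 30; it replaces the reductively generated allylmetal by a stable allylsilane that reacts only once the aldehyde is activated. Alcohol 20 is esterified with 2-[(trimethylsilyl)methyl]acrylic acid (DCC, DMAP) to the 2-[(trimethylsilyl)methyl]acrylate F1. Ring-closing metathesis (Grubbs II) gives the 3-[(trimethylsilyl)methyl]butenolide F2, and acetal cleavage as in step 13 gives the aldehyde F3. BF3·OEt2 at −78 °C and 2 mM then closes the ring by an intramolecular Hosomi–Sakurai allylation through an open transition state, which should favour the 8β-alcohol F4. Acylation of F4 with methacrylic anhydride/DMAP (retention) gives 30. The same acylation applies if step 14 itself delivers the 8β-alcohol.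

Step 15 (inversion at C8). The alkoxyphosphonium ion may eliminate across C8–C9, the phosphine may add to the α-methylene lactone, or the ester may form with retention. The fallback sets out from 28 and comes back at 30; it is a phosphine-free two-stage SN2 inversion. Chloromethanesulfonyl chloride/pyridine converts 28 into the chloromethanesulfonate F5, which caesium methacrylate/18-crown-6 in toluene displaces with inversion to give 30.

Step 12 (butenolide metathesis). The ruthenium carbene may be lost by reaction at the allylic bromide, and closure onto the hindered 2-substituted acrylate may be slow. The fallback sets out from 20 and comes back at 24; the bromide is introduced only after the metathesis. Acid 21 and 4-methoxybenzyl alcohol (NaH, THF) give 2-{[(4-methoxybenzyl)oxy]methyl}acrylic acid F6. Esterification of 20 with it (DCC, DMAP) gives the acrylate F7, and metathesis (Grubbs II) gives the 3-{[(4-methoxybenzyl)oxy]methyl}butenolide F8. DDQ frees the 3-(hydroxymethyl)butenolide F9, and CBr4/PPh3 converts it into 24.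

Further compounds
F1 | step 14 | (2E,4S,6Z,8S,9E)-4-(acetyloxy)-2-{[(tert-butyldimethylsilyl)oxy]methyl}-1-(1,3-dioxolan-2-yl)-6-methylundeca-2,6,9-trien-8-yl 2-[(trimethylsilyl)methyl]prop-2-enoate | CC(C)(C)[Si](C)(C)OC/C(CC1OCCO1)=C/[C@@H](OC(C)=O)C/C(C)=C\[C@@H](OC(=O)C(=C)C[Si](C)(C)C)/C=C/C
F2 | step 14 | (1Z,4S,5E)-6-{[(tert-butyldimethylsilyl)oxy]methyl}-7-(1,3-dioxolan-2-yl)-2-methyl-1-{(2R)-5-oxo-4-[(trimethylsilyl)methyl]-2,5-dihydrofuran-2-yl}hepta-1,5-dien-4-yl acetate | CC(C)(C)[Si](C)(C)OC/C(CC1OCCO1)=C/[C@@H](OC(C)=O)C/C(C)=C\[C@H]1OC(=O)C(C[Si](C)(C)C)=C1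
F3 | step 14 | (1Z,4S,5E)-6-{[(tert-butyldimethylsilyl)oxy]methyl}-2-methyl-8-oxo-1-{(2R)-5-oxo-4-[(trimethylsilyl)methyl]-2,5-dihydrofuran-2-yl}octa-1,5-dien-4-yl acetate | CC(C)(C)[Si](C)(C)OC/C(CC=O)=C/[C@@H](OC(C)=O)C/C(C)=C\[C@H]1OC(=O)C(C[Si](C)(C)C)=C1
F4 | step 14 | (3aR,4R,6E,8S,10Z,11aR)-6-{[(tert-butyldimethylsilyl)oxy]methyl}-4-hydroxy-10-methyl-3-methylidene-2-oxo-2,3,3a,4,5,8,9,11a-octahydrocyclodeca[b]furan-8-yl acetate (8β-alcohol) | O[C@@H]1C/C(CO[Si](C)(C)C(C)(C)C)=C\[C@@H](OC(C)=O)C/C(C)=C\[C@H]2OC(=O)C(=C)[C@@H]21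
F5 | step 15 | (3aS,4S,6E,8S,10Z,11aR)-6-{[(tert-butyldimethylsilyl)oxy]methyl}-4-{[(chloromethyl)sulfonyl]oxy}-10-methyl-3-methylidene-2-oxo-2,3,3a,4,5,8,9,11a-octahydrocyclodeca[b]furan-8-yl acetate | ClCS(=O)(=O)O[C@H]1C/C(CO[Si](C)(C)C(C)(C)C)=C\[C@@H](OC(C)=O)C/C(C)=C\[C@H]2OC(=O)C(=C)[C@@H]21
F6 | step 12 | 2-{[(4-methoxybenzyl)oxy]methyl}prop-2-enoic acid | C=C(COCc1ccc(OC)cc1)C(=O)O
F7 | step 12 | (2E,4S,6Z,8S,9E)-4-(acetyloxy)-2-{[(tert-butyldimethylsilyl)oxy]methyl}-1-(1,3-dioxolan-2-yl)-6-methylundeca-2,6,9-trien-8-yl 2-{[(4-methoxybenzyl)oxy]methyl}prop-2-enoate | CC(C)(C)[Si](C)(C)OC/C(CC1OCCO1)=C/[C@@H](OC(C)=O)C/C(C)=C\[C@@H](OC(=O)C(=C)COCc2ccc(OC)cc2)/C=C/C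
F8 | step 12 | (1Z,4S,5E)-6-{[(tert-butyldimethylsilyl)oxy]methyl}-7-(1,3-dioxolan-2-yl)-1-[(2R)-4-{[(4-methoxybenzyl)oxy]methyl}-5-oxo-2,5-dihydrofuran-2-yl]-2-methylhepta-1,5-dien-4-yl acetate | CC(C)(C)[Si](C)(C)OC/C(CC1OCCO1)=C/[C@@H](OC(C)=O)C/C(C)=C\[C@H]1OC(=O)C(COCc2ccc(OC)cc2)=C1
F9 | step 12 | (1Z,4S,5E)-6-{[(tert-butyldimethylsilyl)oxy]methyl}-7-(1,3-dioxolan-2-yl)-1-[(2R)-4-(hydroxymethyl)-5-oxo-2,5-dihydrofuran-2-yl]-2-methylhepta-1,5-dien-4-yl acetate | CC(C)(C)[Si](C)(C)OC/C(CC1OCCO1)=C/[C@@H](OC(C)=O)C/C(C)=C\[C@H]1OC(=O)C(CO)=C1
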